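The synthesis rests on cutting the bond between the methyl-bearing oxirane carbon C7 and the oxirane CH C8. This is the fusion bond shared by the 7,8-oxirane and carbocycle B. C8 is allylic to C9=C10(Br) and C7 is at ketone level, so one operation can form the bond. That operation is an intramolecular allylic sulfonium ylide epoxidation, which closes ring B and the oxirane together and sets C7 and C8. The precursor is a monocyclic ring-A bromochloride whose quaternary C6 carries an acetyl group and a CMe2–C(Br)=CH–CH2–S+ chain. An asymmetric Diels–Alder reaction sets C5/C6, a temporary oxepene fixes the alkene geometry, and a bromolactone relays C6 to C2/C3. Late epoxidation of the vinyl bromide completes the target.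

Key step: step 12

Numbering used throughout (chamigrane type): ring A = C1H2–C2–C3(CH3)–C4H2–C5–C6; ring B = C6–C7(CH3)–C8–C9–C10–C11(CH3)2; C6 is the later spiro atom. β is the face of ring A that carries C7, and α is the face that carries C11.
Assumption: the enantiomer of the oxazaborolidinium salt is taken to be the one leaving open the face of 3 that leads to (5S,6R)-5.

Step 1
Reactants: 1 dimethyl 2,2-dimethylsuccinate
Product: 2 dimethyl 2-(hydroxymethylidene)-3,3-dimethylbutanedioate (enol of the 2-formyl diester)
Conditions: HCO2Me, NaH, cat. MeOH, Et2O, 0 °C → rt; aq HCl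
Reagents that add atoms: methyl formate (COC=O)
Why: Crossed Claisen condensation (C-formylation); the C6 methylene is the only enolisable position of 1 and methyl formate cannot self-condense, so a single stabilised enolate should form and bring in C5.

Step 2
Reactants: 2 dimethyl 2-(hydroxymethylidene)-3,3-dimethylbutanedioate
Product: 3 methyl 4,4-dimethyl-5-oxo-4,5-dihydrofuran-3-carboxylate
Conditions: p-TsOH (5 mol %), toluene, reflux, removal of MeOH
Reagents that add atoms: none
Why: Acid-catalysed enol lactonisation (5-exo-trig transesterification) is driven by the gem-dimethyl effect and loss of methanol, and the quaternary C11 blocks isomerisation to a 2(5H)-furanone.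

Step 3
Reactants: 3 methyl 4,4-dimethyl-5-oxo-4,5-dihydrofuran-3-carboxylate; 4 isoprene
Product: 5 methyl (3aR,7aS)-3,3,6-trimethyl-2-oxo-3,4,7,7a-tetrahydro-1-benzofuran-3a(2H)-carboxylate (cis-fused lactone, 5S,6R)
Conditions: o-tolyl-oxazaborolidine·Tf2NH (20 mol %, used as whichever enantiomer delivers (5S,6R)-5), 4 (5 equiv), CH2Cl2, −40 → 0 °C
Reagents that add atoms: none
Why: Catalytic asymmetric Diels–Alder reaction; the ester polarises C5=C6 so that isoprene adds in the "para" sense (C3 methyl opposite C6), suprafacial addition to the cyclic dienophile forces C5–O and C11 cis, and the chiral Lewis acid shields one enantiotopic face to set 5S,6R.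

Step 4
Reactants: 5 cis-fused lactone ester
Product: 7 oxepan-4-one ester (5S,6R), via hydroxy enone 6 (not isolated)
Conditions: CH2=CHMgBr (1.1 equiv), THF, −78 → 0 °C; aq NH4Cl; DBU (0.2 equiv), MeCN, rt
Reagents that add atoms: vinylmagnesium bromide (C=C[Mg]Br)
Why: Grignard mono-addition to the γ-lactone (far less shielded than the doubly neopentyl ester) stops at the magnesium hemiketal, and the released hydroxy enone closes by base-catalysed 7-endo-trig oxa-Michael addition, helped by the cis C5–O/C11 arrangement and the Thorpe–Ingold effect; no stereocentre is formed.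

Step 5
Reactants: 7 oxepan-4-one ester
Product: 8 C9=C10 enol triflate of 7
Conditions: KHMDS, PhNTf2, THF, −78 °C
Reagents that add atoms: N-phenylbis(trifluoromethanesulfonimide) (O=S(=O)(N(c1ccccc1)S(=O)(=O)C(F)(F)F)C(F)(F)F)
Why: Kinetic enolate O-triflation; C9 is the only α-CH position because C11 and C6 are quaternary, and cyclic β-alkoxy enolates of the tetrahydropyranone type do not eliminate at −78 °C.

Step 6
Reactants: 8 enol triflate
Product: 9 methyl (5aR,9aS)-4-bromo-5,5,8-trimethyl-5,6,9,9a-tetrahydro-1-benzoxepine-5a(2H)-carboxylate (C10 vinyl bromide in the oxepene)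
Conditions: [Cp*Ru(MeCN)3]OTf (5 mol %), LiBr (3 equiv), DMI, 60 °C
Reagents that add atoms: lithium bromide ([Li+].[Br-])
Why: Ruthenium-catalysed alkenyl triflate–halide exchange puts bromine on C10 while the seven-membered ring holds C8 and C11 cis on C9=C10, the contra-steric geometry that an open chain would not adopt.

Step 7
Reactants: 9 oxepene vinyl bromide ester
Product: 10 bromolactone (2S,3S,5S,6R): C7(=O)–O–C3 δ-lactone bridging ring A on the β-face, C2–Br on the α-face, oxepene unchanged
Conditions: NBS, MeCN–H2O (20:1), 0 °C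
Reagents that add atoms: N-bromosuccinimide (O=C1CCC(=O)N1Br); water (O)
Why: Bromolactonisation with participation of the axial ester carbonyl; Markovnikov attack of the C7 carbonyl oxygen on C3 from the β-face requires the bromonium ion on the α-face, so C6 sets C2–Br trans and C3–O cis to C7, the dioxocarbenium ion is hydrolysed with loss of methanol, and the electron-poor vinyl bromide is left alone.

Step 8
Reactants: 10 bromolactone
Product: 12 bromohydrin methyl ketone (2S,3S,5S,6R), via bicyclic enol ether 11 (not isolated)
Conditions: Tebbe reagent, cat. pyridine, THF–toluene, −40 → 0 °C; aq NaOH, filter; oxalic acid (cat.), THF–H2O, 0 °C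
Reagents that add atoms: Tebbe reagent (C=[Ti](C1C=CC=C1)C1C=CC=C1.C[Al](C)Cl); water (O)
Why: Tebbe methylenation of the strained lactone followed by mild enol ether hydrolysis converts the C7 carboxyl carbon into the methyl ketone without base, and only C7–O chemistry is involved, so the C3–O configuration is kept.

Step 9
Reactants: 12 bromohydrin methyl ketone
Product: 13 bromochloride methyl ketone (2S,3S,5S,6R)
Conditions: SOCl2, CH2Cl2, −20 °C → rt
Reagents that add atoms: thionyl chloride (O=S(Cl)Cl)
Why: Chlorodehydroxylation with neighbouring-group participation; ionisation of the C3 chlorosulfite (or of the bridged hemiketal form, in which C2–Br is antiperiplanar to C3–O) should give the α-face bromonium ion, which chloride opens at the tertiary C3 from the β-face, giving overall retention (3S).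

Step 10
Reactants: 13 bromochloride methyl ketone
Product: 14 1-[(1R,2S,4S,5S)-5-bromo-4-chloro-1-[(3E)-3,5-dibromo-2-methylpent-3-en-2-yl]-4-methyl-2-(trimethylsilyloxy)cyclohexyl]ethanone
Conditions: TMSBr, CH2Cl2, −40 → 0 °C
Reagents that add atoms: bromotrimethylsilane (C[Si](C)(C)Br)
Why: Silyl halide ether cleavage; TMSBr silylates the ring oxygen and bromide attacks the primary allylic C8 (SN2) rather than the neopentyl-like C5, which frees the (E)-bromoallyl bromide with the ring-derived geometry and protects C5–OH in the same operation.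

Step 11
Reactants: 14 (E)-allylic bromide TMS ether
Product: 15 S-allylic tetrahydrothiophenium tetrafluoroborate of 14
Conditions: tetrahydrothiophene (3 equiv), NaBF4, acetone, rt
Reagents that add atoms: tetrahydrothiophene (C1CCSC1); sodium tetrafluoroborate ([Na+].F[B-](F)(F)F)
Why: S-Alkylation (SN2) of the sulfide by the primary allylic bromide with exchange to a non-nucleophilic counter-ion; the hindered secondary bromide, tertiary chloride and vinyl bromide should not react.

Step 12
Reactants: 15 tetrahydrothiophenium tetrafluoroborate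
Product: 18 O-TMS prepacifenol (2S,3S,5S,6R,7S,8R), via allyl ylide 16 (not isolated), via betaine 17 (not isolated)
Conditions: LiHMDS (1.1 equiv), THF, −78 → −20 °C
Reagents that add atoms: none
Why: LiHMDS removes the most acidic proton (C8–H, allylic and α to S+) to give allyl ylide 16, C8 adds reversibly to the C7 ketone to give betaine 17, and the C7 alkoxide then expels tetrahydrothiophene from C8 with inversion. The closest known reaction type is the Johnson–Corey–Chaykovsky epoxidation in its intramolecular, epoxy-annulating form, in which tethered (allylic) sulfonium ylides turn ketones into ring-fused (vinyl)oxiranes. Ring B closes 6-exo-trig at the carbonyl carbon and the oxirane closes 3-exo-tet, so the single new C7–C8 bond becomes the fusion bond of both rings. C7 (S) is controlled by C6/C5: in the cyclohexene-like half-chair the CH(OTMS) branch C5 sits equatorial and C1H2 axial, which keeps the pseudoaxial sulfonium away from C5 and puts the axial alkoxide on the C5 side of ring B; C8 (R) follows because only the betaine with O− and S+ trans-diaxial can close, the cis betaine reverting to 16. The step needs C8 deprotonation rather than ketone enolisation or ring-CH2 deprotonation (pKa gap, −78 °C), α- rather than γ-attack (γ would give a cyclobutane at the fully substituted C10), and survival of the halides (equatorial C2–Br and C3–Cl lack antiperiplanar hydrogens; C9–H is syn to C10–Br). The (E)-alkene inherited from the oxepene holds C8 within bonding distance of C7, and the silyl ether blocks retro-aldol cleavage of C5–C6.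

Step 13
Reactants: 18 O-TMS prepacifenol
Product: 20 prepacifenol epoxide (2S,3S,5S,6R,7S,8R,9R,10R), via O-TMS prepacifenol epoxide 19 (not isolated)
Conditions: DMDO, acetone–CH2Cl2, 0 °C → rt; evaporate; NH4F, MeOH, 0 °C
Reagents that add atoms: dimethyldioxirane (CC1(C)OO1)
Why: Neutral dioxirane epoxidation of the vinyl bromide should occur anti to the allylic 7,8-oxirane oxygen and to the pseudoaxial C11 methyl (trans-diepoxide, 9R,10R), the silyl ether prevents oxidation of C5–OH, and near-neutral fluoride methanolysis then removes the TMS group.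

Compound list
1 | dimethyl 2,2-dimethylsuccinate | COC(=O)CC(C)(C)C(=O)OC | starting material
2 | dimethyl 2-(hydroxymethylidene)-3,3-dimethylbutanedioate | COC(=O)C(=CO)C(C)(C)C(=O)OC | intermediate
3 | methyl 4,4-dimethyl-5-oxo-4,5-dihydrofuran-3-carboxylate | COC(=O)C1=COC(=O)C1(C)C | intermediate
4 | isoprene | C=CC(C)=C | starting material
5 | methyl (3aR,7aS)-3,3,6-trimethyl-2-oxo-3,4,7,7a-tetrahydro-1-benzofuran-3a(2H)-carboxylate | CC1(C)[C@@]2(CC=C(C)C[C@@H]2OC1=O)C(=O)OC | intermediate
6 | methyl (1R,6S)-6-hydroxy-4-methyl-1-(2-methyl-3-oxopent-4-en-2-yl)cyclohex-3-ene-1-carboxylate (hydroxy enone, not isolated) | C=CC(=O)C(C)(C)[C@@]1(CC=C(C)C[C@@H]1O)C(=O)OC | intermediate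
7 | methyl (5aR,9aS)-5,5,8-trimethyl-4-oxo-2,3,4,5,6,9-hexahydro-1-benzoxepine-5a(9aH)-carboxylate | CC1(C)[C@@]2(CC=C(C)C[C@@H]2OCCC1=O)C(=O)OC | intermediate
8 | methyl (5aR,9aS)-5,5,8-trimethyl-4-(trifluoromethylsulfonyloxy)-5,6,9,9a-tetrahydro-1-benzoxepine-5a(2H)-carboxylate | CC1(C)[C@@]2(CC=C(C)C[C@@H]2OCC=C1OS(=O)(=O)C(F)(F)F)C(=O)OC | intermediate
9 | methyl (5aR,9aS)-4-bromo-5,5,8-trimethyl-5,6,9,9a-tetrahydro-1-benzoxepine-5a(2H)-carboxylate | CC1(C)[C@@]2(CC=C(C)C[C@@H]2OCC=C1Br)C(=O)OC | intermediate
10 | bromolactone (2S,3S,5S,6R): β-face C7(=O)–O–C3 lactone bridge, α-C2–Br, oxepene vinyl bromide | CC1(C)[C@@]2(C[C@H](Br)[C@]3(C)C[C@@H]2OCC=C1Br)C(=O)O3 | intermediate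
11 | bicyclic enol ether (C7=CH2 analogue of 10, not isolated) | CC1(C)[C@@]2(C[C@H](Br)[C@]3(C)C[C@@H]2OCC=C1Br)C(=C)O3 | intermediate
12 | bromohydrin methyl ketone (2S,3S,5S,6R): C6 acetyl, β-C3–OH, α-C2–Br, oxepene vinyl bromide | CC1(C)[C@@]2(C[C@H](Br)[C@@](C)(O)C[C@@H]2OCC=C1Br)C(C)=O | intermediate
13 | bromochloride methyl ketone (2S,3S,5S,6R): as 12 with β-C3–Cl | CC1(C)[C@@]2(C[C@H](Br)[C@@](C)(Cl)C[C@@H]2OCC=C1Br)C(C)=O | intermediate
14 | 1-[(1R,2S,4S,5S)-5-bromo-4-chloro-1-[(3E)-3,5-dibromo-2-methylpent-3-en-2-yl]-4-methyl-2-(trimethylsilyloxy)cyclohexyl]ethanone | BrC/C=C(/Br)C(C)(C)[C@@]1(C[C@H](Br)[C@@](C)(Cl)C[C@@H]1O[Si](C)(C)C)C(C)=O | intermediate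
15 | (E)-allylic tetrahydrothiophenium tetrafluoroborate derived from 14 (S+ on C8) | C1CC[S+](C1)C/C=C(/Br)C(C)(C)[C@@]1(C[C@H](Br)[C@@](C)(Cl)C[C@@H]1O[Si](C)(C)C)C(C)=O.F[B-](F)(F)F | intermediate
16 | allyl ylide (C8 carbanion of 15, not isolated) | C1CC[S+](C1)[CH-]/C=C(/Br)C(C)(C)[C@@]1(C[C@H](Br)[C@@](C)(Cl)C[C@@H]1O[Si](C)(C)C)C(C)=O | intermediate
17 | betaine (7S,8S): ring B closed, C7–O− and C8–S+ trans (not isolated) | CC1(C)[C@@]2(C[C@H](Br)[C@@](C)(Cl)C[C@@H]2O[Si](C)(C)C)[C@](C)([O-])[C@@H]([S+]2CCCC2)C=C1Br | intermediate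
18 | O-TMS prepacifenol (2S,3S,5S,6R,7S,8R) | CC1(C)[C@@]2(C[C@H](Br)[C@@](C)(Cl)C[C@@H]2O[Si](C)(C)C)[C@]2(C)O[C@@H]2C=C1Br | intermediate
19 | O-TMS prepacifenol epoxide (not isolated) | CC1(C)[C@@]2(C[C@H](Br)[C@@](C)(Cl)C[C@@H]2O[Si](C)(C)C)[C@]2(C)O[C@@H]2[C@H]2O[C@]21Br | intermediate
20 | prepacifenol epoxide | CC1(C)[C@@]2(C[C@H](Br)[C@@](C)(Cl)C[C@@H]2O)[C@]2(C)O[C@@H]2[C@H]2O[C@]21Br | target

Total step count: 13. Longest linear sequence: 13 steps (from 1).

Steps most likely to fail

Step 9. Three processes may spoil it. Chloride may open the bromonium ion at C2 instead of C3, which transposes the halogens. An unbridged C3 cation may be captured from the α-face, which erodes retention. Proton loss may compete with substitution. The fallback introduces chloride on the rigid bicycle and builds the ketone afterwards. It sets out from 10. TiCl4 in CH2Cl2 at −78 °C ionises the tertiary C3–O bond of the lactone, where C2–Br is locked antiperiplanar, and the titanium carboxylate returns chloride on the β-face to give the chloro acid F1. Oxalyl chloride with cat. DMF gives the acid chloride F2. Me2CuLi in Et2O at −78 °C converts this into the methyl ketone, and the route is rejoined at 13 without passing through 11 and 12.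

Step 12. Addition to a carbonyl flanked by two quaternary carbons may be slower than enolisation of the methyl ketone. It may also be slower than a [2,3]-shift of a ring-deprotonated ylide. In addition, facial selectivity at C7 may be poor. The fallback keeps the same ring closure but separates olefination from oxygen delivery. It sets out from 14. PPh3 in MeCN gives the allylic phosphonium bromide F3. KHMDS in THF (−78 °C → rt) triggers an intramolecular Wittig reaction that forms C7=C8 and gives the bromodiene silyl ether F4. NH4F in MeOH gives the bromodienol F5. VO(acac)2/t-BuOOH, directed by the homoallylic C5–OH, delivers oxygen to the C5 side of C7=C8 to give prepacifenol F6. TMSCl/imidazole rejoins the route at 18.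

Step 3. The trisubstituted dienophile, flanked by a quaternary carbon, may react too slowly, so that isoprene polymerises. Face discrimination may also be insufficient because the α-carbon carries no hydrogen for a second contact with the catalyst. The fallback replaces catalysis by resolution. It sets out from 3 and 4. An achiral promoter (EtAlCl2, or 12 kbar without a promoter) gives the racemic cis-fused adduct F7. AlMe3-mediated aminolysis of the lactone with (S)-1-phenylethylamine gives two diastereomeric hydroxy amides, which are separated by chromatography. The (5S,6R)-hydroxy amide F8 relactonises with p-TsOH in hot toluene, and the route is rejoined at 5.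

Further compounds
F1 | step 9 | chloro acid (2S,3S,5S,6R): C6–CO2H analogue of 13 | CC1(C)[C@@]2(C[C@H](Br)[C@@](C)(Cl)C[C@@H]2OCC=C1Br)C(=O)O
F2 | step 9 | acid chloride of F1 | CC1(C)[C@@]2(C[C@H](Br)[C@@](C)(Cl)C[C@@H]2OCC=C1Br)C(=O)Cl
F3 | step 12 | (E)-allylic triphenylphosphonium bromide derived from 14 | c1ccccc1[P+](c1ccccc1)(c1ccccc1)C/C=C(/Br)C(C)(C)[C@@]1(C[C@H](Br)[C@@](C)(Cl)C[C@@H]1O[Si](C)(C)C)C(C)=O.[Br-]
F4 | step 12 | spirocyclic 10-bromo-7,9-diene, C5–OTMS | CC1(C)[C@@]2(C[C@H](Br)[C@@](C)(Cl)C[C@@H]2O[Si](C)(C)C)C(C)=CC=C1Br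
F5 | step 12 | spirocyclic 10-bromo-7,9-dien-5-ol | CC1(C)[C@@]2(C[C@H](Br)[C@@](C)(Cl)C[C@@H]2O)C(C)=CC=C1Br
F6 | step 12 | prepacifenol | CC1(C)[C@@]2(C[C@H](Br)[C@@](C)(Cl)C[C@@H]2O)[C@]2(C)O[C@@H]2C=C1Br
F7 | step 3 | rac-5 (cis-fused racemate) | CC1(C)C2(CC=C(C)CC2OC1=O)C(=O)OC
F8 | step 3 | (5S,6R)-hydroxy amide of (S)-1-phenylethylamine | C[C@H](NC(=O)C(C)(C)[C@@]1(CC=C(C)C[C@@H]1O)C(=O)OC)c1ccccc1
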